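The chalcone is cut on both sides of its ketone carbon: C1' of ring A–C(=O) and C(=O)–Cα. A three-component carbonylative Heck coupling joins an aryl iodide, carbon monoxide and 4-acetoxystyrene, installing the carbonyl, the E-enone and ring B in one operation on a ring A that already carries the (R)-configured side chain. The feature exploited is that C1' is one of two equivalent ring positions (C4/C6) ortho to oxygen in a 2-alkylresorcinol diether, so directed lithiation–iodination marks it unambiguously. The precursor is the 4-iodo-2-alkylresorcinol bis-MOM ether with a triethylsilyl-protected tertiary carbinol, whose stereocentre derives from Sharpless epoxidation of geraniol.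

Key step: step 8

Remark: CIP analysis gives R at the carbinol carbon of the target. The priority order O > C2 branch > C4 branch > CH3 is the same in the epoxide, the diol, the iodide and the target, so the descriptor is carried through unchanged. The organopalladium species of the key step are turnover intermediates of the catalyst and are described there, not numbered.

Step 1
Reactants: 1 geraniol
Product: 2 (2R,3R)-2,3-epoxygeraniol
Conditions: Ti(OiPr)4 (5 mol %), D-(−)-DET (7 mol %), t-BuOOH (decane), 4 Å MS, CH2Cl2, −20 °C
Reagents that add atoms: tert-butyl hydroperoxide, CC(C)(C)OO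
Why: Katsuki–Sharpless asymmetric epoxidation, in which only the titanium-bound allylic alkene receives the peroxide oxygen (the remote C6=C7 alkene is untouched) and the D-tartrate ligand sets both new stereocentres as (2R,3R) by reagent-controlled facial selection on the E-alkene.

Step 2
Reactants: 2 (2R,3R)-2,3-epoxygeraniol
Product: 3 (3R)-3,7-dimethyloct-6-ene-1,3-diol
Conditions: NaAlH2(OCH2CH2OCH3)2, THF, 0 °C → rt; aq. KNaC4H4O6 work-up
Reagents that add atoms: none
Why: Regioselective reductive opening of a 2,3-epoxy alcohol, in which the aluminate bound to the C1 oxygen delivers hydride to C2 (also the less substituted epoxide carbon), so the C3–O bond and its R configuration are not touched and the 1,3-diol should result.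

Step 3
Reactants: 3 (3R)-3,7-dimethyloct-6-ene-1,3-diol
Product: 4 (3R)-1-iodo-3,7-dimethyloct-6-en-3-ol
Conditions: PPh3, I2, imidazole, CH2Cl2, 0 °C (diol added last)
Reagents that add atoms: iodine, II
Why: Appel-type iodination under Garegg–Samuelsson conditions, in which I2 is consumed by PPh3 before the substrate is added so the alkene is spared, the primary alcohol is displaced by iodide in an SN2 step via its alkoxyphosphonium salt, and the hindered tertiary alcohol does not react at 0 °C.

Step 4
Reactants: 4 (3R)-1-iodo-3,7-dimethyloct-6-en-3-ol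
Product: 5 triethyl{[(3R)-1-iodo-3,7-dimethyloct-6-en-3-yl]oxy}silane
Conditions: TESOTf, 2,6-lutidine, CH2Cl2, −78 → 0 °C
Reagents that add atoms: triethylsilyl trifluoromethanesulfonate, CC[Si](CC)(CC)OS(=O)(=O)C(F)(F)F
Why: Silylation of a tertiary alcohol with a silyl triflate and a hindered pyridine base, a standard protection that tolerates the primary iodide and the alkene and masks the acidic OH before the organolithium steps.

Step 5
Reactants: 6 resorcinol
Product: 7 1,3-bis(methoxymethoxy)benzene
Conditions: MOMCl, i-Pr2NEt, CH2Cl2, 0 °C → rt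
Reagents that add atoms: chloromethyl methyl ether, COCCl
Why: Williamson-type O-alkylation of both phenols with the chloromethyl ether gives the bis-acetal, whose two MOM-oxy groups serve as the directing groups for both later lithiations.

Step 6
Reactants: 7 1,3-bis(methoxymethoxy)benzene; 5 triethyl{[(3R)-1-iodo-3,7-dimethyloct-6-en-3-yl]oxy}silane
Product: 9 {[(3R)-1-[2,6-bis(methoxymethoxy)phenyl]-3,7-dimethyloct-6-en-3-yl]oxy}triethylsilane, via 2-lithio-1,3-bis(methoxymethoxy)benzene 8 (not isolated)
Conditions: n-BuLi, THF, 0 °C → rt; then 5, DMPU, −20 °C → rt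
Reagents that add atoms: none
Why: Directed ortho-metalation at C2 between the two cooperating MOM-oxy groups, followed by SN2 alkylation of the aryllithium with the primary iodide, in which the stereocentre sits two carbons from the reacting centre and is not touched.

Step 7
Reactants: 9 {[(3R)-1-[2,6-bis(methoxymethoxy)phenyl]-3,7-dimethyloct-6-en-3-yl]oxy}triethylsilane
Product: 11 {[(3R)-1-[3-iodo-2,6-bis(methoxymethoxy)phenyl]-3,7-dimethyloct-6-en-3-yl]oxy}triethylsilane, via C4-aryllithium 10 (not isolated)
Conditions: n-BuLi, TMEDA, THF, 0 °C; then I2, THF, −78 °C; aq. Na2S2O3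
Reagents that add atoms: iodine, II
Why: Second directed ortho-metalation, now at C4 (C4 and C6 are interchanged by rotation about the aryl–CH2 bond, so only one product is possible), followed by iodinolysis of the aryllithium, which at −78 °C should be far faster than any reaction of I2 with the trisubstituted alkene.

Step 8
Reactants: 11 {[(3R)-1-[3-iodo-2,6-bis(methoxymethoxy)phenyl]-3,7-dimethyloct-6-en-3-yl]oxy}triethylsilane; 12 carbon monoxide; 13 4-acetoxystyrene
Product: 14 4-[(1E)-3-{3-[(3R)-3,7-dimethyl-3-(triethylsilyloxy)oct-6-en-1-yl]-2,4-bis(methoxymethoxy)phenyl}-3-oxoprop-1-en-1-yl]phenyl acetate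
Conditions: [Pd(cinnamyl)Cl]2 (2.5 mol %), n-BuP(1-Ad)2 (10 mol %), Et3N, CO (10 bar), 13 (3 equiv), 1,4-dioxane, 100 °C
Reagents that add atoms: none
Why: Zerovalent palladium adds oxidatively to the C1'–I bond of 11, the electron-rich arylpalladium iodide takes up CO by migratory insertion, and the aroylpalladium species adds across the vinyl group of 13 with the acyl carbon on the terminal CH2 and palladium on the benzylic carbon; syn β-hydride elimination then releases the enone and Et3N returns the hydridopalladium iodide to the zerovalent state. The closest known reaction type is the palladium-catalysed carbonylative Heck coupling of aryl iodides with styrenes, an established chalcone synthesis. No ring is closed and no stereocentre is created; the alkene should emerge E because the syn elimination proceeds from the rotamer that keeps aroyl and aryl groups anti. The step needs CO insertion to precede alkene insertion, linear and not branched acyl transfer, and discrimination between the styrene and the side-chain alkene. These are secured by CO pressure and the high migratory aptitude of the ortho,para-dioxygenated aryl group, by benzylic stabilisation of palladium after insertion together with the steric preference for the terminal carbon, and by the trisubstituted, unactivated character of the C6=C7 alkene, which should not insert under these conditions.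

Step 9
Reactants: 14 4-[(1E)-3-{3-[(3R)-3,7-dimethyl-3-(triethylsilyloxy)oct-6-en-1-yl]-2,4-bis(methoxymethoxy)phenyl}-3-oxoprop-1-en-1-yl]phenyl acetate
Product: 16 (2E)-1-{3-[(3R)-3,7-dimethyl-3-(triethylsilyloxy)oct-6-en-1-yl]-2,4-dihydroxyphenyl}-3-(4-hydroxyphenyl)prop-2-en-1-one, via bis(trimethylsilyl) ether 15 (not isolated)
Conditions: TMSOTf, 2,2'-bipyridyl, CH3CN, 0 °C → rt; then K2CO3, MeOH–H2O, rt; aq. NH4Cl
Reagents that add atoms: none
Why: Chemoselective MOM cleavage with a silyl triflate–2,2'-bipyridyl pair, in which the buffered silyl triflate converts each aryl MOM ether into the aryl TMS ether (the methoxymethyl fragment passes to bipyridyl and is hydrolysed to formaldehyde and methanol), so no protic acid is present that could trigger chroman or flavanone formation, and the basic aqueous methanol then removes the TMS groups and the ring B acetate while the tertiary TES ether survives.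

Step 10
Reactants: 16 (2E)-1-{3-[(3R)-3,7-dimethyl-3-(triethylsilyloxy)oct-6-en-1-yl]-2,4-dihydroxyphenyl}-3-(4-hydroxyphenyl)prop-2-en-1-one
Product: 17 (2E)-1-{2,4-dihydroxy-3-[(3R)-3-hydroxy-3,7-dimethyloct-6-en-1-yl]phenyl}-3-(4-hydroxyphenyl)prop-2-en-1-one
Conditions: HF·pyridine, pyridine, THF, 0 °C → rt
Reagents that add atoms: none
Why: Fluoride-mediated desilylation of the tertiary TES ether with pyridine-buffered HF, mild enough to leave the 2'-hydroxychalcone, the tertiary alcohol and the trisubstituted alkene unchanged and breaking only the Si–O bond, so the stereocentre is not touched.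

Compound list
1 | geraniol, (2E)-3,7-dimethylocta-2,6-dien-1-ol | CC(C)=CCC/C(C)=C/CO | starting material
2 | (2R,3R)-2,3-epoxygeraniol, [(2R,3R)-3-methyl-3-(4-methylpent-3-en-1-yl)oxiran-2-yl]methanol | CC(C)=CCC[C@@]1(C)O[C@@H]1CO | intermediate
3 | (3R)-3,7-dimethyloct-6-ene-1,3-diol | CC(C)=CCC[C@@](C)(O)CCO | intermediate
4 | (3R)-1-iodo-3,7-dimethyloct-6-en-3-ol | CC(C)=CCC[C@@](C)(O)CCI | intermediate
5 | triethyl{[(3R)-1-iodo-3,7-dimethyloct-6-en-3-yl]oxy}silane | CC(C)=CCC[C@@](C)(O[Si](CC)(CC)CC)CCI | intermediate
6 | resorcinol, benzene-1,3-diol | Oc1cccc(O)c1 | starting material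
7 | 1,3-bis(methoxymethoxy)benzene | COCOc1cccc(OCOC)c1 | intermediate
8 | 2-lithio-1,3-bis(methoxymethoxy)benzene (not isolated) | COCOc1cccc(OCOC)c1[Li] | intermediate
9 | {[(3R)-1-[2,6-bis(methoxymethoxy)phenyl]-3,7-dimethyloct-6-en-3-yl]oxy}triethylsilane | CC(C)=CCC[C@@](C)(O[Si](CC)(CC)CC)CCc1c(OCOC)cccc1OCOC | intermediate
10 | C4-aryllithium of 9, {[(3R)-1-[3-lithio-2,6-bis(methoxymethoxy)phenyl]-3,7-dimethyloct-6-en-3-yl]oxy}triethylsilane (not isolated) | CC(C)=CCC[C@@](C)(O[Si](CC)(CC)CC)CCc1c(OCOC)ccc([Li])c1OCOC | intermediate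
11 | {[(3R)-1-[3-iodo-2,6-bis(methoxymethoxy)phenyl]-3,7-dimethyloct-6-en-3-yl]oxy}triethylsilane | CC(C)=CCC[C@@](C)(O[Si](CC)(CC)CC)CCc1c(OCOC)ccc(I)c1OCOC | intermediate
12 | carbon monoxide | [C-]#[O+] | starting material
13 | 4-acetoxystyrene, 4-ethenylphenyl acetate | C=Cc1ccc(OC(C)=O)cc1 | starting material
14 | 4-[(1E)-3-{3-[(3R)-3,7-dimethyl-3-(triethylsilyloxy)oct-6-en-1-yl]-2,4-bis(methoxymethoxy)phenyl}-3-oxoprop-1-en-1-yl]phenyl acetate | CC(C)=CCC[C@@](C)(O[Si](CC)(CC)CC)CCc1c(OCOC)ccc(C(=O)/C=C/c2ccc(OC(C)=O)cc2)c1OCOC | intermediate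
15 | 4-[(1E)-3-{3-[(3R)-3,7-dimethyl-3-(triethylsilyloxy)oct-6-en-1-yl]-2,4-bis(trimethylsilyloxy)phenyl}-3-oxoprop-1-en-1-yl]phenyl acetate (not isolated) | CC(C)=CCC[C@@](C)(O[Si](CC)(CC)CC)CCc1c(O[Si](C)(C)C)ccc(C(=O)/C=C/c2ccc(OC(C)=O)cc2)c1O[Si](C)(C)C | intermediate
16 | (2E)-1-{3-[(3R)-3,7-dimethyl-3-(triethylsilyloxy)oct-6-en-1-yl]-2,4-dihydroxyphenyl}-3-(4-hydroxyphenyl)prop-2-en-1-one | CC(C)=CCC[C@@](C)(O[Si](CC)(CC)CC)CCc1c(O)ccc(C(=O)/C=C/c2ccc(O)cc2)c1O | intermediate
17 | (2E)-1-{2,4-dihydroxy-3-[(3R)-3-hydroxy-3,7-dimethyloct-6-en-1-yl]phenyl}-3-(4-hydroxyphenyl)prop-2-en-1-one | CC(C)=CCC[C@@](C)(O)CCc1c(O)ccc(C(=O)/C=C/c2ccc(O)cc2)c1O | target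

Total step count: 10. Longest linear sequence: 9 steps (geraniol through steps 1, 2, 3, 4, 6, 7, 8, 9, 10).

Steps most likely to fail

Step 8. The alkene may insert into the arylpalladium species before CO is taken up, giving direct arylation of the styrene. The hindered ortho-alkoxy aroylpalladium may also be reduced, or the styrene may polymerise thermally. The fallback builds the enone by enolate chemistry and sets out from 9. Lithiation as in step 7 gives aryllithium 10, which is acylated with N-methoxy-N-methylacetamide (THF, −78 °C → 0 °C) to the aryl methyl ketone F1. Claisen–Schmidt condensation of F1 with commercial 4-(methoxymethoxy)benzaldehyde (KOH, EtOH, rt) should give the tris-MOM E-chalcone F2, the E geometry arising from the E1cB dehydration. Cleavage of the three MOM ethers with TMSOTf/2,2'-bipyridyl in CH3CN and aqueous work-up returns the route at 16.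

Step 6. The basic, doubly ortho-substituted aryllithium may cause E2 elimination of the iodide, or may substitute too slowly at a chain that carries a bulky quaternary centre. The fallback replaces the SN2 alkylation by a cross-coupling and sets out from 7 and 5. Aryllithium 8, made as in step 6, is quenched with I2 to give 2-iodo-1,3-bis(methoxymethoxy)benzene F3. Iodide 5 is converted with Zn dust and LiCl in THF into the alkylzinc iodide F4. Negishi coupling of F3 with F4 (Pd(OAc)2, SPhos, THF, rt → 50 °C) comes back to the route at 9.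

Step 9. Acetal cleavage may stall at the 2'-position next to the carbonyl, the silyl triflate may activate the enone, or the liberated 2'-phenol may add to the enone in a conjugate cyclisation. The fallback moves the protecting-group exchange ahead of the key step and sets out from 11. TESOTf/2,2'-bipyridyl in CH3CN should convert both aryl MOM ethers directly into aryl triethylsilyl ethers, giving the tris(triethylsilyl) iodide F5. Carbonylative Heck coupling of F5 with 12 and 13 under the conditions of step 8 gives the silyl-protected chalcone acetate F6. K2CO3 in MeOH then removes the acetate and both aryl silyl ethers and returns the route at 16.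

Further compounds
F1 | step 8 | 1-{3-[(3R)-3,7-dimethyl-3-(triethylsilyloxy)oct-6-en-1-yl]-2,4-bis(methoxymethoxy)phenyl}ethan-1-one | CC(C)=CCC[C@@](C)(O[Si](CC)(CC)CC)CCc1c(OCOC)ccc(C(C)=O)c1OCOC
F2 | step 8 | (2E)-1-{3-[(3R)-3,7-dimethyl-3-(triethylsilyloxy)oct-6-en-1-yl]-2,4-bis(methoxymethoxy)phenyl}-3-[4-(methoxymethoxy)phenyl]prop-2-en-1-one | CC(C)=CCC[C@@](C)(O[Si](CC)(CC)CC)CCc1c(OCOC)ccc(C(=O)/C=C/c2ccc(OCOC)cc2)c1OCOC
F3 | step 6 | 2-iodo-1,3-bis(methoxymethoxy)benzene | COCOc1cccc(OCOC)c1I
F4 | step 6 | [(3R)-3,7-dimethyl-3-(triethylsilyloxy)oct-6-en-1-yl]zinc iodide | CC(C)=CCC[C@@](C)(O[Si](CC)(CC)CC)CC[Zn]I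
F5 | step 9 | {[(3R)-1-[3-iodo-2,6-bis(triethylsilyloxy)phenyl]-3,7-dimethyloct-6-en-3-yl]oxy}triethylsilane | CC(C)=CCC[C@@](C)(O[Si](CC)(CC)CC)CCc1c(O[Si](CC)(CC)CC)ccc(I)c1O[Si](CC)(CC)CC
F6 | step 9 | 4-[(1E)-3-{3-[(3R)-3,7-dimethyl-3-(triethylsilyloxy)oct-6-en-1-yl]-2,4-bis(triethylsilyloxy)phenyl}-3-oxoprop-1-en-1-yl]phenyl acetate | CC(C)=CCC[C@@](C)(O[Si](CC)(CC)CC)CCc1c(O[Si](CC)(CC)CC)ccc(C(=O)/C=C/c2ccc(OC(C)=O)cc2)c1O[Si](CC)(CC)CC
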